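**Retrosynthetic overview**

1. The target is reached by desilylation and ester reduction of a diaryl ether in which ring B is a methyl 3-hydroxy-5-methylbenzoate and ring A carries a free carboxyl group and the silyl-protected (S)-carbinol.
2. Key disconnection C2'–C3' of ring B. Ring B has the ether oxygen (C1'), the hydroxyl (C2') and the carbinol carbon (on C6') on three contiguous carbons, and its C4' methyl lies between two CH positions (C3', C5'). C3' and that methyl are therefore the two methyls of an isopropylidene group, and C2' and the C6' carbinol carbon are the ester carbons of a 2-aryloxy-3-(2-methylprop-1-enyl)butenedioate, which folds by an aromatising vinylogous Dieckmann condensation.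
3. The open chain comes from addition–elimination of the ring A phenol on dimethyl 2-iodo-3-(2-methylprop-1-enyl)butenedioate, itself made from dimethyl but-2-ynedioate by carbocupration–iodination. The ring A carboxyl is an allyl ester up to this point and is freed before the fold, because an ester ortho to the ether oxygen would be acylated by any carbanion at C1' (5-exo closure to a benzofuran-3-one), whereas a carboxylate cannot be.
4. The ring A phenol comes from 4-hydroxy-2-methoxybenzaldehyde: isobutyl addition, oxidation and Corey–Bakshi–Shibata reduction set the (S)-centre, and lithiation between the OMe and OCH2OMe groups brings in the carboxyl carbon.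
5. Ring order: ring A is bought; ring B is the only ring made, in step 11.

Key step: step 11

Remark: ring B locants (C1' ether oxygen, C2' OH, C4' methyl, C6' carbinol carbon) are also used for the open-chain carbons that become them. The alkene geometry of 18, 19 and 20 is left open because it is erased in trienolate 20. TBS = tert-butyldimethylsilyl.

**Route**

Step 1
Reactants: 1 4-hydroxy-2-methoxybenzaldehyde
Product: 2 2-methoxy-4-(methoxymethoxy)benzaldehyde
Conditions: MeOCH2Cl, iPr2NEt, CH2Cl2, 0 °C to rt
Reagents that add atoms: chloromethyl methyl ether, COCCl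
Why: O-alkylation of the acidic para-formyl phenol with the α-chloro ether gives the methoxymethyl acetal that later directs the lithiation.

Step 2
Reactants: 2 2-methoxy-4-(methoxymethoxy)benzaldehyde; 3 isobutylmagnesium bromide
Product: 4 rac-1-[2-methoxy-4-(methoxymethoxy)phenyl]-3-methylbutan-1-ol
Conditions: THF, −20 to 0 °C; aq. NH4Cl
Reagents that add atoms: 3 isobutylmagnesium bromide, CC(C)C[Mg]Br
Why: Grignard addition to the aryl aldehyde is fast at low temperature, and the racemic centre is of no concern because it is reoxidised in step 3.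

Step 3
Reactants: 4 rac-1-[2-methoxy-4-(methoxymethoxy)phenyl]-3-methylbutan-1-ol
Product: 5 1-[2-methoxy-4-(methoxymethoxy)phenyl]-3-methylbutan-1-one
Conditions: Dess–Martin periodinane, NaHCO3, CH2Cl2, rt
Reagents that add atoms: none
Why: Dess–Martin oxidation of a benzylic secondary alcohol under bicarbonate buffering leaves the acid-labile acetal intact.

Step 4
Reactants: 5 1-[2-methoxy-4-(methoxymethoxy)phenyl]-3-methylbutan-1-one
Product: 6 (1S)-1-[2-methoxy-4-(methoxymethoxy)phenyl]-3-methylbutan-1-ol
Conditions: (R)-2-methyl-CBS-oxazaborolidine (0.1 equiv), BH3·SMe2, THF, −20 °C; MeOH quench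
Reagents that add atoms: none
Why: Corey–Bakshi–Shibata reduction, in which the (R)-oxazaborolidine–borane complex binds the ketone with the aryl group as the large substituent and delivers hydride to the Re face, should set the (S)-carbinol centre that is carried unchanged to the target.

Step 5
Reactants: 6 (1S)-1-[2-methoxy-4-(methoxymethoxy)phenyl]-3-methylbutan-1-ol
Product: 7 tert-butyl{(1S)-1-[2-methoxy-4-(methoxymethoxy)phenyl]-3-methylbutoxy}dimethylsilane
Conditions: TBSCl, imidazole, DMF, rt
Reagents that add atoms: tert-butyldimethylsilyl chloride, CC(C)(C)[Si](C)(C)Cl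
Why: imidazole-promoted silylation gives a benzylic silyl ether that should tolerate the organolithium, amide-base and borohydride steps and is cleaved by fluoride at the end.

Step 6
Reactants: 7 tert-butyl{(1S)-1-[2-methoxy-4-(methoxymethoxy)phenyl]-3-methylbutoxy}dimethylsilane; 8 prop-2-enyl chloroformate
Product: 10 prop-2-enyl 3-[(1S)-1-(tert-butyldimethylsilyloxy)-3-methylbutyl]-2-methoxy-6-(methoxymethoxy)benzoate, via aryllithium 9 (not isolated)
Conditions: n-BuLi, TMEDA, THF, −78 to 0 °C; then inverse addition to ClCO2CH2CH=CH2, THF, −78 °C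
Reagents that add atoms: 8 prop-2-enyl chloroformate, C=CCOC(=O)Cl; n-butyllithium, [Li]CCCC (lithium is held in 9 only)
Why: directed ortho-metalation takes place at the ring CH flanked by the methoxy and methoxymethoxy groups, the most acidic and doubly coordinated site, and acylation of 9 by excess chloroformate installs the carboxyl carbon as an ester that zerovalent palladium can later cleave.

Step 7
Reactants: 10 prop-2-enyl 3-[(1S)-1-(tert-butyldimethylsilyloxy)-3-methylbutyl]-2-methoxy-6-(methoxymethoxy)benzoate
Product: 12 prop-2-enyl 3-[(1S)-1-(tert-butyldimethylsilyloxy)-3-methylbutyl]-6-hydroxy-2-methoxybenzoate, via aryl trimethylsilyl ether 11 (not isolated)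
Conditions: TMSOTf, 2,2'-bipyridyl, CH2Cl2, 0 °C to rt; then H2O, aq. NaHCO3
Reagents that add atoms: trimethylsilyl trifluoromethanesulfonate, C[Si](C)(C)OS(=O)(=O)C(F)(F)F (its silyl group is held in 11 only)
Why: the silyl triflate–bipyridyl complex cleaves aryl methoxymethyl ethers through the aryl silyl ether under non-protic conditions, so the benzylic silyl ether, its (S)-centre and the allyl ester should survive.

Step 8
Reactants: 13 (2-methylprop-1-enyl)magnesium bromide; 14 dimethyl but-2-ynedioate
Product: 17 dimethyl (2E)-2-iodo-3-(2-methylprop-1-enyl)but-2-enedioate, via alkenylcopper reagent 15 (not isolated), via vinylcopper adduct 16 (not isolated)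
Conditions: CuBr·SMe2, THF, −40 °C; then 14, −78 °C; then I2, −78 to 0 °C; aq. Na2S2O3
Reagents that add atoms: 13 (2-methylprop-1-enyl)magnesium bromide, CC(C)=C[Mg]Br; iodine, II; CuBr·SMe2, Br[Cu].CSC (copper is held in 15 and 16 only)
Why: carbocupration, the syn addition of an organocopper reagent across an activated alkyne, gives an α-cuprio enoate whose carbon–copper bond is cleaved by iodine, and the alkene geometry obtained is of no consequence later.

Step 9
Reactants: 12 prop-2-enyl 3-[(1S)-1-(tert-butyldimethylsilyloxy)-3-methylbutyl]-6-hydroxy-2-methoxybenzoate; 17 dimethyl (2E)-2-iodo-3-(2-methylprop-1-enyl)but-2-enedioate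
Product: 18 dimethyl 2-{2-[(prop-2-enyloxy)carbonyl]-4-[(1S)-1-(tert-butyldimethylsilyloxy)-3-methylbutyl]-3-methoxyphenoxy}-3-(2-methylprop-1-enyl)but-2-enedioate (alkene isomers)
Conditions: Cs2CO3, DMF, 0 °C to rt
Reagents that add atoms: none
Why: nucleophilic vinylic substitution by addition–elimination, in which the caesium phenoxide adds to the iodine-bearing carbon (β to the C6' ester) and the stabilised dienolate expels iodide, forms the aryl–O–C1' bond without ever placing a carbanion next to the ring A ester.

Step 10
Reactants: 18 dimethyl 2-{2-[(prop-2-enyloxy)carbonyl]-4-[(1S)-1-(tert-butyldimethylsilyloxy)-3-methylbutyl]-3-methoxyphenoxy}-3-(2-methylprop-1-enyl)but-2-enedioate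
Product: 19 3-[(1S)-1-(tert-butyldimethylsilyloxy)-3-methylbutyl]-6-{[1,4-dimethoxy-3-(2-methylprop-1-enyl)-1,4-dioxobut-2-en-2-yl]oxy}-2-methoxybenzoic acid (alkene isomers)
Conditions: Pd(PPh3)4 (5 mol %), PhSiH3, CH2Cl2, rt; pH 4 buffer work-up
Reagents that add atoms: none
Why: Tsuji–Trost-type deallylation, in which zerovalent palladium ionises the allyl ester and the silane reduces the π-allyl complex, should leave the methyl esters, the silyl ether and the tetrasubstituted enol ether untouched.

Step 11
Reactants: 19 3-[(1S)-1-(tert-butyldimethylsilyloxy)-3-methylbutyl]-6-{[1,4-dimethoxy-3-(2-methylprop-1-enyl)-1,4-dioxobut-2-en-2-yl]oxy}-2-methoxybenzoic acid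
Product: 21 3-[(1S)-1-(tert-butyldimethylsilyloxy)-3-methylbutyl]-6-[2-hydroxy-6-(methoxycarbonyl)-4-methylphenoxy]-2-methoxybenzoic acid, via dilithium trienolate 20 (not isolated)
Conditions: LiN(SiMe3)2 (3.3 equiv), THF, −78 °C, then 0 °C to rt; aq. NH4Cl, pH 4
Reagents that add atoms: LiN(SiMe3)2, [Li]N([Si](C)(C)C)[Si](C)(C)C (lithium is held in 20 only)
Why: Proposed new method: after the ring A acid has become its lithium carboxylate, the base removes a proton from one of the two equivalent terminal methyl groups to give trienolate 20, whose charge runs from the new CH2 terminus through C4', C5', C6' and C1' into the ester attached to C1'; on warming, this terminus bonds to that ester carbon (the C2'–C3' bond), methoxide is lost and the cyclohexa-2,4-dienone is deprotonated to the aromatic ring B phenoxide, an irreversible sink. The closest known reaction type is the base-induced aromatising cyclisation of prenal-derived alkylidenemalonates to salicylates, together with the Stobbe-type benzannulation of dienyl half-esters, and it has not been shown with an aryloxy group on the carbon that carries the attacked ester. Ring B closes by attack on the ester carbonyl with the nucleophilic C3'=C4' π bond inside the new ring, a 6-(enolendo)-exo-trig closure that can equally be read as a disrotatory 6π electrocyclisation of the 1-oxido-1-methoxytriene followed by loss of methoxide. No stereocentre is formed, and the (S)-silyloxy centre is remote from every anionic site. The step needs attack at the C1' ester and not at the C6' ester or at ring A: closure on the C6' ester would be a disfavoured 5-(enolendo)-exo-trig process with no aromatic outcome, the ring A carboxyl is a carboxylate and so cannot be acylated by the α-carbon C1', and the two methyl groups are equivalent. Either alkene isomer of 19 can be used because the C1'–C6' bond has single-bond character in 20, and complete deprotonation at −78 °C before warming keeps the released methoxide away from any neutral enol ether.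

Step 12
Reactants: 21 3-[(1S)-1-(tert-butyldimethylsilyloxy)-3-methylbutyl]-6-[2-hydroxy-6-(methoxycarbonyl)-4-methylphenoxy]-2-methoxybenzoic acid
Product: 22 3-[(1S)-1-(tert-butyldimethylsilyloxy)-3-methylbutyl]-6-[2-hydroxy-6-(hydroxymethyl)-4-methylphenoxy]-2-methoxybenzoic acid
Conditions: LiBH4 (5 equiv), MeOH (5 equiv), THF, 0 °C to rt; aq. NH4Cl
Reagents that add atoms: none
Why: lithium borohydride reduces the methyl ester to the benzylic alcohol, whereas the hindered 2,6-disubstituted lithium carboxylate of ring A and the phenoxide are inert to it (chemoselective reduction of an ester beside a carboxylate).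

Step 13
Reactants: 22 3-[(1S)-1-(tert-butyldimethylsilyloxy)-3-methylbutyl]-6-[2-hydroxy-6-(hydroxymethyl)-4-methylphenoxy]-2-methoxybenzoic acid
Product: 23 6-[2-hydroxy-6-(hydroxymethyl)-4-methylphenoxy]-3-[(1S)-1-hydroxy-3-methylbutyl]-2-methoxybenzoic acid
Conditions: Bu4NF (4 equiv), THF, rt; aq. NH4Cl, pH 4
Reagents that add atoms: none
Why: fluoride-induced cleavage of the Si–O bond under non-acidic conditions avoids ionisation of the electron-rich benzylic carbinol and lactonisation, so the target should be obtained with the (S)-centre untouched.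

**Compound list**

1 | 4-hydroxy-2-methoxybenzaldehyde | COc1cc(O)ccc1C=O | starting material
2 | 2-methoxy-4-(methoxymethoxy)benzaldehyde | COCOc1ccc(C=O)c(OC)c1 | intermediate
3 | isobutylmagnesium bromide | CC(C)C[Mg]Br | starting material
4 | rac-1-[2-methoxy-4-(methoxymethoxy)phenyl]-3-methylbutan-1-ol | COCOc1ccc(C(O)CC(C)C)c(OC)c1 | intermediate
5 | 1-[2-methoxy-4-(methoxymethoxy)phenyl]-3-methylbutan-1-one | COCOc1ccc(C(=O)CC(C)C)c(OC)c1 | intermediate
6 | (1S)-1-[2-methoxy-4-(methoxymethoxy)phenyl]-3-methylbutan-1-ol | COCOc1ccc([C@@H](O)CC(C)C)c(OC)c1 | intermediate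
7 | tert-butyl{(1S)-1-[2-methoxy-4-(methoxymethoxy)phenyl]-3-methylbutoxy}dimethylsilane | COCOc1ccc([C@@H](O[Si](C)(C)C(C)(C)C)CC(C)C)c(OC)c1 | intermediate
8 | prop-2-enyl chloroformate | C=CCOC(=O)Cl | starting material
9 | {3-[(1S)-1-(tert-butyldimethylsilyloxy)-3-methylbutyl]-2-methoxy-6-(methoxymethoxy)phenyl}lithium | [Li]c1c(OC)c([C@@H](O[Si](C)(C)C(C)(C)C)CC(C)C)ccc1OCOC | intermediate
10 | prop-2-enyl 3-[(1S)-1-(tert-butyldimethylsilyloxy)-3-methylbutyl]-2-methoxy-6-(methoxymethoxy)benzoate | C=CCOC(=O)c1c(OC)c([C@@H](O[Si](C)(C)C(C)(C)C)CC(C)C)ccc1OCOC | intermediate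
11 | prop-2-enyl 3-[(1S)-1-(tert-butyldimethylsilyloxy)-3-methylbutyl]-2-methoxy-6-(trimethylsilyloxy)benzoate | C=CCOC(=O)c1c(OC)c([C@@H](O[Si](C)(C)C(C)(C)C)CC(C)C)ccc1O[Si](C)(C)C | intermediate
12 | prop-2-enyl 3-[(1S)-1-(tert-butyldimethylsilyloxy)-3-methylbutyl]-6-hydroxy-2-methoxybenzoate | C=CCOC(=O)c1c(OC)c([C@@H](O[Si](C)(C)C(C)(C)C)CC(C)C)ccc1O | intermediate
13 | (2-methylprop-1-enyl)magnesium bromide | CC(C)=C[Mg]Br | starting material
14 | dimethyl but-2-ynedioate | COC(=O)C#CC(=O)OC | starting material
15 | (2-methylprop-1-enyl)copper | CC(C)=C[Cu] | intermediate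
16 | dimethyl 2-cuprio-3-(2-methylprop-1-enyl)but-2-enedioate (copper cis to the alkenyl group) | [Cu]/C(C(=O)OC)=C(\C=C(C)C)C(=O)OC | intermediate
17 | dimethyl (2E)-2-iodo-3-(2-methylprop-1-enyl)but-2-enedioate | I/C(C(=O)OC)=C(\C=C(C)C)C(=O)OC | intermediate
18 | dimethyl 2-{2-[(prop-2-enyloxy)carbonyl]-4-[(1S)-1-(tert-butyldimethylsilyloxy)-3-methylbutyl]-3-methoxyphenoxy}-3-(2-methylprop-1-enyl)but-2-enedioate (alkene isomers) | C=CCOC(=O)c1c(OC)c([C@@H](O[Si](C)(C)C(C)(C)C)CC(C)C)ccc1OC(C(=O)OC)=C(C(=O)OC)C=C(C)C | intermediate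
19 | 3-[(1S)-1-(tert-butyldimethylsilyloxy)-3-methylbutyl]-6-{[1,4-dimethoxy-3-(2-methylprop-1-enyl)-1,4-dioxobut-2-en-2-yl]oxy}-2-methoxybenzoic acid (alkene isomers) | OC(=O)c1c(OC)c([C@@H](O[Si](C)(C)C(C)(C)C)CC(C)C)ccc1OC(C(=O)OC)=C(C(=O)OC)C=C(C)C | intermediate
20 | dilithium trienolate of 19 (lithium carboxylate and lithium ester enolate) | [Li]OC(=O)c1c(OC)c([C@@H](O[Si](C)(C)C(C)(C)C)CC(C)C)ccc1OC(=C(OC)O[Li])C(C(=O)OC)=CC(C)=C | intermediate
21 | 3-[(1S)-1-(tert-butyldimethylsilyloxy)-3-methylbutyl]-6-[2-hydroxy-6-(methoxycarbonyl)-4-methylphenoxy]-2-methoxybenzoic acid | COC(=O)c1cc(C)cc(O)c1Oc1ccc([C@@H](O[Si](C)(C)C(C)(C)C)CC(C)C)c(OC)c1C(=O)O | intermediate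
22 | 3-[(1S)-1-(tert-butyldimethylsilyloxy)-3-methylbutyl]-6-[2-hydroxy-6-(hydroxymethyl)-4-methylphenoxy]-2-methoxybenzoic acid | OCc1cc(C)cc(O)c1Oc1ccc([C@@H](O[Si](C)(C)C(C)(C)C)CC(C)C)c(OC)c1C(=O)O | intermediate
23 | 6-[2-hydroxy-6-(hydroxymethyl)-4-methylphenoxy]-3-[(1S)-1-hydroxy-3-methylbutyl]-2-methoxybenzoic acid | COc1c([C@@H](O)CC(C)C)ccc(Oc2c(O)cc(C)cc2CO)c1C(=O)O | target

**Step count**

Total: 13 steps. Longest linear sequence: 12 steps (steps 1 to 7 and 9 to 13); step 8 is a one-step side branch.

**Steps most likely to fail**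

Step 11 (proposed new method). What may go wrong: deprotonation may be incomplete or misdirected; the trienolate may stay in the extended geometry about C5'–C6' and merely be reprotonated to deconjugated isomers; or intermolecular Michael addition may lead to oligomers before the ring closes. The fallback uses known chemistry, nucleophilic aromatic substitution followed by Dakin oxidation, and sets out from phenol 12. 2-Fluoro-5-methylbenzoic acid is lithiated next to fluorine with lithium 2,2,6,6-tetramethylpiperidide and formylated with DMF to 2-fluoro-3-formyl-5-methylbenzoic acid F1, which is methylated (MeI, K2CO3, DMF) to methyl 2-fluoro-3-formyl-5-methylbenzoate F2. Phenol 12 and F2 (K2CO3, DMF, 60 °C) should give the diaryl ether aldehyde F3, since the fluorine is activated by an ortho formyl and an ortho ester group. mCPBA in CH2Cl2 converts the formyl group into the aryl formate F4, and mild methanolysis (Et3N, MeOH) gives the ring B phenol allyl ester F5. Deallylation as in step 10 (Pd(PPh3)4, PhSiH3) returns to the route at 21.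

Step 9. What may go wrong: addition–elimination at the fully substituted iodo-alkene carbon may be slow for the hydrogen-bonded, weakly nucleophilic phenoxide, so that loss of iodine from 17 or its base-induced self-condensation takes over. The fallback forms the C1'=C6' double bond last by Horner–Wadsworth–Emmons olefination and sets out from 12. O–H insertion catalysed by Rh2(OAc)4 with methyl diazo(dimethoxyphosphoryl)acetate (toluene, 80 °C) gives the aryloxy phosphonoacetate F6. Grignard reagent 13 and dimethyl oxalate (THF, −78 °C) give methyl 4-methyl-2-oxopent-3-enoate F7. Olefination of F7 with F6 under mild conditions (LiCl, DBU, MeCN) returns to the route at 18.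

Step 8. What may go wrong: 14 may oligomerise under the organocopper reagent, a second alkenyl group may add, or the vinylcopper adduct may be protonated before iodine traps it. The fallback uses cross-coupling on a dihalide and sets out from 14. Addition of bromine (CH2Cl2, rt) gives dimethyl (2E)-2,3-dibromobut-2-enedioate F8. Suzuki–Miyaura mono-coupling of excess F8 with 2-methylprop-1-enylboronic acid pinacol ester (Pd(PPh3)4, K3PO4, dioxane, 60 °C) gives dimethyl 2-bromo-3-(2-methylprop-1-enyl)but-2-enedioate F9. F9 reacts with 12 under the conditions of step 9 and returns to the route at 18.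

**Further compounds**

F1 | step 11 | 2-fluoro-3-formyl-5-methylbenzoic acid | Cc1cc(C=O)c(F)c(C(=O)O)c1
F2 | step 11 | methyl 2-fluoro-3-formyl-5-methylbenzoate | COC(=O)c1cc(C)cc(C=O)c1F
F3 | step 11 | prop-2-enyl 3-[(1S)-1-(tert-butyldimethylsilyloxy)-3-methylbutyl]-6-[2-formyl-6-(methoxycarbonyl)-4-methylphenoxy]-2-methoxybenzoate | C=CCOC(=O)c1c(OC)c([C@@H](O[Si](C)(C)C(C)(C)C)CC(C)C)ccc1Oc1c(C=O)cc(C)cc1C(=O)OC
F4 | step 11 | prop-2-enyl 3-[(1S)-1-(tert-butyldimethylsilyloxy)-3-methylbutyl]-6-[2-(formyloxy)-6-(methoxycarbonyl)-4-methylphenoxy]-2-methoxybenzoate | C=CCOC(=O)c1c(OC)c([C@@H](O[Si](C)(C)C(C)(C)C)CC(C)C)ccc1Oc1c(OC=O)cc(C)cc1C(=O)OC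
F5 | step 11 | prop-2-enyl 3-[(1S)-1-(tert-butyldimethylsilyloxy)-3-methylbutyl]-6-[2-hydroxy-6-(methoxycarbonyl)-4-methylphenoxy]-2-methoxybenzoate | C=CCOC(=O)c1c(OC)c([C@@H](O[Si](C)(C)C(C)(C)C)CC(C)C)ccc1Oc1c(O)cc(C)cc1C(=O)OC
F6 | step 9 | prop-2-enyl 3-[(1S)-1-(tert-butyldimethylsilyloxy)-3-methylbutyl]-6-[1-(dimethoxyphosphoryl)-2-methoxy-2-oxoethoxy]-2-methoxybenzoate | C=CCOC(=O)c1c(OC)c([C@@H](O[Si](C)(C)C(C)(C)C)CC(C)C)ccc1OC(C(=O)OC)P(=O)(OC)OC
F7 | step 9 | methyl 4-methyl-2-oxopent-3-enoate | COC(=O)C(=O)C=C(C)C
F8 | step 8 | dimethyl (2E)-2,3-dibromobut-2-enedioate | COC(=O)/C(Br)=C(\Br)C(=O)OC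
F9 | step 8 | dimethyl 2-bromo-3-(2-methylprop-1-enyl)but-2-enedioate | COC(=O)C(Br)=C(C(=O)OC)C=C(C)C
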